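The 2,6,6-trimethylcyclohexene (C1' = stereocentre bearing the benzylic CH2, C2'(Me)=C3', C4'H2, C5'H2, C6'Me2) is a disguised Diels–Alder adduct: its C2'=C3' alkene lies opposite the C5'–C6' bond, so an isobutene equivalent can be laid across an (E)-1-substituted 2-methylbutadiene. A chiral oxazaborolidinium-catalysed [4+2] cycloaddition of (2E)-3-methylpenta-2,4-dienyl benzoate with methacrolein forms C4'–C5' and the hindered C1'–C6' bond to a fully substituted carbon in one operation and sets C1'. Wolff–Kishner reduction then turns the formyl group into the second C6' methyl. The (R)-α-cyclogeranyl unit is finally joined, as its zinc reagent, to C-6 of ring A of a 6-iodokaempferol silyl ether.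

Key step: step 3

Assumption: the (S)-oxazaborolidinium catalyst is taken to deliver dienes to the Re face of C-α of bound methacrolein (its sense with cyclopentadiene) and the formyl group is taken to be endo with the open-chain diene, so the (R)-catalyst is specified; should the exo mode dominate in practice, the (S)-catalyst leads to the same (1'R) series.

Step 1
Reactants: 1 (2E)-3-methylpent-2-en-4-yn-1-ol
Product: 2 (2E)-3-methylpenta-2,4-dien-1-ol
Conditions: Zn dust activated with Cu(OAc)2 and AgNO3, MeOH/H2O (1:1), 45 °C
Reagents that add atoms: none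
Why: Activated-zinc semi-reduction of a conjugated alkyne, which stops at the alkene and neither reduces nor isomerises the E-trisubstituted double bond; no stereocentre is formed.

Step 2
Reactants: 2 (2E)-3-methylpenta-2,4-dien-1-ol
Product: 3 (2E)-3-methylpenta-2,4-dien-1-yl benzoate
Conditions: BzCl, Et3N, DMAP (cat.), CH2Cl2, 0 °C
Reagents that add atoms: benzoyl chloride, O=C(Cl)c1ccccc1
Why: DMAP-catalysed esterification of the primary allylic alcohol; the benzoate is a weak Lewis base that should not tie up the boron catalyst of step 3 and is cleaved by the base of step 4.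

Step 3
Reactants: 3 (2E)-3-methylpenta-2,4-dien-1-yl benzoate; 4 methacrolein (2-methylprop-2-enal)
Product: 5 [(1S,6R)-6-formyl-2,6-dimethylcyclohex-2-en-1-yl]methyl benzoate (CHO cis to CH2OBz)
Conditions: (R)-3,3-diphenyl-1-(o-tolyl)tetrahydro-1H,3H-pyrrolo[1,2-c][1,3,2]oxazaborole (20 mol %), Tf2NH (18 mol %), excess dienophile, CH2Cl2, −78 → −40 °C
Reagents that add atoms: none
Why: Coordination of methacrolein to the chiral oxazaborolidinium cation lowers its LUMO and lets the s-cis (E)-diene add in a concerted but asynchronous [4+2] cycloaddition in which every atom of both partners ends up in the adduct, the closest known type being the cationic-oxazaborolidine-catalysed Diels–Alder reaction of 2-substituted acroleins with open-chain dienes. The six-membered ring is closed by intermolecular cycloaddition, suprafacial on both partners, with the bond from the unsubstituted diene terminus to the enal β-carbon (C4'–C5') leading and the bond from C1' to the α-carbon (C1'–C6', to the quaternary centre) following. C6' is set by the catalyst, which should expose only the Si face of the α-carbon of the bound s-trans enal; C1' is set relative to C6' by the formyl-endo approach and the E geometry of the diene, which places CH2OBz outside and hence cis to CHO. The step needs "ortho" regiochemistry, endo selectivity and one enal face: the 1-substituent should outweigh the 2-methyl group as regiodirector (as with other 1,2-dialkylbutadienes such as 1-vinylcyclohexene) and the unhindered CH2 terminus takes the leading bond, the Lewis-acid-bound formyl group prefers the endo position, and the weakly basic benzoate does not compete for the catalyst. Because C6' loses its chirality in step 4, any exo diastereomer (which would lead to the enantiomer) is removed by chromatography at this stage.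

Step 4
Reactants: 5 [(1S,6R)-6-formyl-2,6-dimethylcyclohex-2-en-1-yl]methyl benzoate
Product: 7 [(1R)-2,6,6-trimethylcyclohex-2-en-1-yl]methanol ((R)-α-cyclogeraniol), via hydrazone 6 (not isolated)
Conditions: N2H4·H2O, KOH, diethylene glycol, 130 °C, then 200 °C
Reagents that add atoms: none
Why: Wolff–Kishner reduction (Huang-Minlon procedure): the aldehyde has no α-hydrogen and C1' is not enolisable, so CHO should become CH3 without touching the stereocentre, while KOH saponifies the benzoate in the same pot.

Step 5
Reactants: 7 [(1R)-2,6,6-trimethylcyclohex-2-en-1-yl]methanol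
Product: 8 (6R)-6-(iodomethyl)-1,5,5-trimethylcyclohex-1-ene
Conditions: I2, PPh3, imidazole, CH2Cl2, 0 °C → rt
Reagents that add atoms: iodine, II
Why: Appel iodination, in which iodide displaces the alkoxyphosphonium group at the primary carbon, one atom away from C1', whose configuration is therefore untouched.

Step 6
Reactants: 9 kaempferol (3,5,7-trihydroxy-2-(4-hydroxyphenyl)-4H-chromen-4-one)
Product: 10 5-hydroxy-3,7-bis(tert-butyldimethylsilyloxy)-2-[4-(tert-butyldimethylsilyloxy)phenyl]-4H-chromen-4-one
Conditions: TBSCl (3.3 equiv), imidazole, DMF, 0 °C → rt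
Reagents that add atoms: tert-butyldimethylsilyl chloride, CC(C)(C)[Si](C)(C)Cl
Why: Phenol silylation, in which the 7-, 4'- and 3-hydroxyls should react while the 5-OH, hydrogen-bonded to the C4 carbonyl and the least nucleophilic, stays free.

Step 7
Reactants: 10 5-hydroxy-3,7-bis(tert-butyldimethylsilyloxy)-2-[4-(tert-butyldimethylsilyloxy)phenyl]-4H-chromen-4-one
Product: 11 5-hydroxy-6-iodo-3,7-bis(tert-butyldimethylsilyloxy)-2-[4-(tert-butyldimethylsilyloxy)phenyl]-4H-chromen-4-one
Conditions: NIS (1.05 equiv), DMF, rt, dark
Reagents that add atoms: N-iodosuccinimide, O=C1CCC(=O)N1I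
Why: Electrophilic aromatic iodination, which under neutral conditions is expected to occur at C-6 of a 5-hydroxy-7-O-substituted flavone, ortho to the free phenol, in preference to C-8.

Step 8
Reactants: 8 (6R)-6-(iodomethyl)-1,5,5-trimethylcyclohex-1-ene; 11 5-hydroxy-6-iodo-3,7-bis(tert-butyldimethylsilyloxy)-2-[4-(tert-butyldimethylsilyloxy)phenyl]-4H-chromen-4-one
Product: 13 5-hydroxy-3,7-bis(tert-butyldimethylsilyloxy)-2-[4-(tert-butyldimethylsilyloxy)phenyl]-6-{[(1R)-2,6,6-trimethylcyclohex-2-en-1-yl]methyl}-4H-chromen-4-one, via alkylzinc iodide 12 (not isolated)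
Conditions: 8, Zn dust, LiCl, THF, 40 °C; then slow addition (1.5 equiv) to 11, Pd(OAc)2 (5 mol %), SPhos (10 mol %), THF, 25 → 50 °C
Reagents that add atoms: none
Why: Negishi cross-coupling: the primary alkylzinc iodide should tolerate the ketone, the silyl ethers and the hydrogen-bonded phenol, and the bulky electron-rich biarylphosphine should speed oxidative addition of zerovalent palladium into the hindered C–I bond and reductive elimination ahead of β-hydride elimination; C1' is not involved.

Step 9
Reactants: 13 5-hydroxy-3,7-bis(tert-butyldimethylsilyloxy)-2-[4-(tert-butyldimethylsilyloxy)phenyl]-6-{[(1R)-2,6,6-trimethylcyclohex-2-en-1-yl]methyl}-4H-chromen-4-one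
Product: 14 Ugonin G (3,5,7-trihydroxy-2-(4-hydroxyphenyl)-6-{[(1R)-2,6,6-trimethylcyclohex-2-en-1-yl]methyl}-4H-chromen-4-one)
Conditions: TBAF, AcOH, THF, 0 °C, argon
Reagents that add atoms: none
Why: Fluoride-mediated desilylation under buffered, non-acidic conditions, which should avoid acid-induced addition of the neighbouring phenols to the C2'=C3' alkene and leaves C1' untouched.

Compound list
1 | (2E)-3-methylpent-2-en-4-yn-1-ol | C#C/C(C)=C/CO | starting material
2 | (2E)-3-methylpenta-2,4-dien-1-ol | C=C/C(C)=C/CO | intermediate
3 | (2E)-3-methylpenta-2,4-dien-1-yl benzoate | C=C/C(C)=C/COC(=O)c1ccccc1 | intermediate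
4 | methacrolein (2-methylprop-2-enal) | CC(=C)C=O | starting material
5 | [(1S,6R)-6-formyl-2,6-dimethylcyclohex-2-en-1-yl]methyl benzoate | CC1=CCC[C@@](C)(C=O)[C@H]1COC(=O)c1ccccc1 | intermediate
6 | [(1S,6R)-6-[(E)-hydrazinylidenemethyl]-2,6-dimethylcyclohex-2-en-1-yl]methanol | CC1=CCC[C@@](C)(/C=N/N)[C@H]1CO | intermediate
7 | [(1R)-2,6,6-trimethylcyclohex-2-en-1-yl]methanol ((R)-α-cyclogeraniol) | CC1=CCCC(C)(C)[C@H]1CO | intermediate
8 | (6R)-6-(iodomethyl)-1,5,5-trimethylcyclohex-1-ene | CC1=CCCC(C)(C)[C@H]1CI | intermediate
9 | kaempferol | O=c1c(O)c(-c2ccc(O)cc2)oc2cc(O)cc(O)c12 | starting material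
10 | 5-hydroxy-3,7-bis(tert-butyldimethylsilyloxy)-2-[4-(tert-butyldimethylsilyloxy)phenyl]-4H-chromen-4-one | CC(C)(C)[Si](C)(C)Oc1ccc(cc1)-c1oc2cc(O[Si](C)(C)C(C)(C)C)cc(O)c2c(=O)c1O[Si](C)(C)C(C)(C)C | intermediate
11 | 5-hydroxy-6-iodo-3,7-bis(tert-butyldimethylsilyloxy)-2-[4-(tert-butyldimethylsilyloxy)phenyl]-4H-chromen-4-one | CC(C)(C)[Si](C)(C)Oc1ccc(cc1)-c1oc2cc(O[Si](C)(C)C(C)(C)C)c(I)c(O)c2c(=O)c1O[Si](C)(C)C(C)(C)C | intermediate
12 | {[(1R)-2,6,6-trimethylcyclohex-2-en-1-yl]methyl}zinc iodide | CC1=CCCC(C)(C)[C@H]1C[Zn]I | intermediate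
13 | 5-hydroxy-3,7-bis(tert-butyldimethylsilyloxy)-2-[4-(tert-butyldimethylsilyloxy)phenyl]-6-{[(1R)-2,6,6-trimethylcyclohex-2-en-1-yl]methyl}-4H-chromen-4-one | CC1=CCCC(C)(C)[C@H]1Cc1c(O[Si](C)(C)C(C)(C)C)cc2oc(-c3ccc(O[Si](C)(C)C(C)(C)C)cc3)c(O[Si](C)(C)C(C)(C)C)c(=O)c2c1O | intermediate
14 | Ugonin G | CC1=CCCC(C)(C)[C@H]1Cc1c(O)cc2oc(-c3ccc(O)cc3)c(O)c(=O)c2c1O | target

Total step count: 9. Longest linear sequence: 7 steps (steps 1, 2, 3, 4, 5, 8, 9); the flavonol branch (steps 6, 7) joins at step 8.

Steps most likely to fail

Step 3. Leakage through the exo pathway or through the other enal face would each invert C1' and erode the enantiomeric purity, and addition with the reversed orientation (directed by the 2-methyl group) would give the regioisomer. The fallback keeps the cycloaddition but removes the dependence on catalyst and on endo/exo control. It sets out from 3: with 4 and EtAlCl2 in CH2Cl2 at −78 °C the racemic cycloadduct F1 should form, and its endo and exo isomers are carried on together because both lead to the same alcohol. Wolff–Kishner reduction as in step 4 would give racemic α-cyclogeraniol F2. (R)-1-Phenylethyl isocyanate (DMAP, toluene, 80 °C) would convert it into the diastereomeric carbamates F3, from which the (1R) carbamate F4 is separated by crystallisation or preparative HPLC. Cleavage of F4 with LiAlH4 in THF comes back to the route at 7.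

Step 8. Slow transmetalation and reductive elimination at the doubly ortho-substituted aryl–palladium centre could let β-hydride elimination, protonation of the zinc reagent by the 5-OH, or homocoupling take over. The fallback sets out from 8: iodine–lithium exchange (t-BuLi, Et2O, −78 °C) and trapping with B-methoxy-9-BBN would give the lithium B-alkyl-B-methoxy borinate F5. A B-alkyl Suzuki–Miyaura coupling of F5 with 11 (PdCl2(dppf), K3PO4, DMF/H2O, 50 °C) comes back to the route at 13; silyl groups lost to the base are of no consequence because step 9 removes them all.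

Step 7. Loss of regiocontrol (attack at C-8, para to the 5-OH, or double iodination) or partial desilylation could occur. The fallback replaces free-phenol substitution by phenoxide-directed ortho delivery. It sets out from 10: TlOAc in CH2Cl2/EtOH would give the monovalent thallium 5-phenoxide F6, and I2 in CH2Cl2 should then deliver iodine to the carbon ortho to the phenoxide oxygen, coming back to the route at 11.

Further compounds
F1 | step 3 | racemic [6-formyl-2,6-dimethylcyclohex-2-en-1-yl]methyl benzoate (cis and trans isomers) | CC1=CCCC(C)(C=O)C1COC(=O)c1ccccc1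
F2 | step 3 | racemic (2,6,6-trimethylcyclohex-2-en-1-yl)methanol | CC1=CCCC(C)(C)C1CO
F3 | step 3 | (2,6,6-trimethylcyclohex-2-en-1-yl)methyl N-[(1R)-1-phenylethyl]carbamate (both diastereomers) | CC1=CCCC(C)(C)C1COC(=O)N[C@H](C)c1ccccc1
F4 | step 3 | [(1R)-2,6,6-trimethylcyclohex-2-en-1-yl]methyl N-[(1R)-1-phenylethyl]carbamate | CC1=CCCC(C)(C)[C@H]1COC(=O)N[C@H](C)c1ccccc1
F5 | step 8 | lithium 9-methoxy-9-{[(1R)-2,6,6-trimethylcyclohex-2-en-1-yl]methyl}-9-boranuidabicyclo[3.3.1]nonane | [Li+].CC1=CCCC(C)(C)[C@H]1C[B-]2(OC)C3CCCC2CCC3
F6 | step 7 | thallium 5-phenoxide of 10 | CC(C)(C)[Si](C)(C)Oc1ccc(cc1)-c1oc2cc(O[Si](C)(C)C(C)(C)C)cc(O[Tl])c2c(=O)c1O[Si](C)(C)C(C)(C)C
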